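The butenolide ring O1–C2(=O)–C3(Me)=C4(CO2H)–C5 is traced back to a but-2-ynyl carbinol: C3≡C4 is the alkyne and C5 carries the free hydroxyl. Its magnesium alkoxide steers an anti carbomagnesiation that places a vinyl group (a masked carboxyl) on C4 and magnesium on C3. Carbon dioxide then delivers C2 and the lactone closes through O1–C2, so three bonds, the ring and the tetrasubstituted alkene geometry arise in one operation. The precursor is (4R)-icos-19-en-2-yn-4-ol, whose chain-end alkene masks the second carboxyl and whose stereocentre comes from asymmetric transfer hydrogenation of the ynone. Ozonolysis and chlorite oxidation then unveil both acids.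

Key step: step 4

Remark: C5 of the target is R (O1 > C4 > side chain > H) and the side chain holds fourteen methylene groups before the terminal carboxyl. The alkynol carbinol that becomes C5 keeps the same spatial arrangement and priority order, so it is also R and carries a hexadec-15-enyl chain; no structure needed correction. The route uses no protecting groups. Partners that deliver atoms (2, 6, 10, 11) are numbered as reactants and repeated on the reagent line.

Step 1
Reactants: 1 11-bromoundec-1-ene; 2 ethyl 6-bromohexanoate
Product: 4 ethyl heptadec-16-enoate, via undec-10-enylmagnesium bromide 3 (not isolated)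
Conditions: Mg, THF, 40 °C; then slow addition to 2, Li2CuCl4 (3 mol%), NMP, THF, 0 °C → rt
Reagents that add atoms: ethyl 6-bromohexanoate (2), CCOC(=O)CCCCCBr
Why: Copper-catalysed sp3–sp3 Grignard–alkyl bromide cross-coupling (Kochi type, NMP as co-solvent) should join C11 to C6 because the primary C–Br bond of 2 is consumed much faster than the ester is attacked when 3 is added slowly at 0 °C, and the terminal alkene is a spectator.

Step 2
Reactants: 4 ethyl heptadec-16-enoate; 5 N,O-dimethylhydroxylamine hydrochloride; 6 prop-1-yn-1-ylmagnesium bromide
Product: 8 icos-19-en-2-yn-4-one, via Weinreb amide 7 (not isolated)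
Conditions: 5, i-PrMgCl, THF, −20 °C; then 6 (0.5 M in THF), −20 °C → rt; inverse quench into cold 1 M HCl
Reagents that add atoms: prop-1-yn-1-ylmagnesium bromide (6), CC#C[Mg]Br
Why: Weinreb ketone synthesis run in one flask from the ester: the chloromagnesium amide formed from 5 and i-PrMgCl converts the ethyl ester into amide 7, whose five-membered magnesium chelate accepts a single propynyl group and collapses to the ynone only on the acidic quench, which also protonates the released amine so that it cannot add to the ynone.

Step 3
Reactants: 8 icos-19-en-2-yn-4-one
Product: 9 (4R)-icos-19-en-2-yn-4-ol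
Conditions: Ru[(R,R)-TsDPEN](p-cymene) (base-free 16-electron complex, 1 mol%), i-PrOH, rt
Reagents that add atoms: none
Why: Noyori asymmetric transfer hydrogenation of an alkyl alkynyl ketone: in the six-membered Ru–H/N–H transition state the alkynyl group takes the place an aryl group occupies next to the arene ligand, so the (R,R) catalyst should deliver hydride to the Si face and set C4 of 9 (the later ring C5) as R, while the isolated alkene and the alkyne are not reduced.

Step 4
Reactants: 9 (4R)-icos-19-en-2-yn-4-ol; 10 vinylmagnesium chloride; 11 carbon dioxide
Product: 14 (5R)-4-ethenyl-5-(hexadec-15-en-1-yl)-3-methylfuran-2(5H)-one, via oxamagnesole chelate 12 (not isolated), via hydroxy dienoic acid 13 (not isolated)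
Conditions: 10 (5 equiv, 1.6 M in THF), THF/cyclohexane, reflux; then CO2 gas, −20 °C → rt; then 2 M HCl, rt
Reagents that add atoms: vinylmagnesium chloride (10), C=C[Mg]Cl; carbon dioxide (11), O=C=O
Why: The first equivalent of 10 deprotonates the hydroxyl of 9 (ethene is lost), and the magnesium alkoxide guides a second equivalent so that the vinyl group bonds to the alkyne carbon next to the carbinol (C4) while magnesium bonds to the methyl-bearing carbon (C3) on the opposite face, giving the five-membered O–Mg–C3=C4–C5 chelate 12; carbon dioxide then inserts into the C3–Mg bond with retention of alkene geometry to give the magnesium salt of 13. The closest known reaction type is the alkoxide-directed anti-carbomagnesiation of propargylic alcohols by vinyl Grignard reagents with carbon dioxide quench to butenolides, applied here to a secondary but-2-ynyl carbinol. The one ring formed, the butenolide, closes on acidification by 5-exo-trig attack of the C5 hydroxyl on the cis carboxyl group (O1–C2), which the Z geometry of 13 makes spontaneous. No stereocentre is created; C5 is carried over from 9 because neither its C–O nor its C–H bond is touched, the alkoxide keeping C5–H non-acidic under the basic conditions. The step needs regioselectivity (vinyl to C4, not C3) and anti selectivity, and the C5 alkoxide secures both, since the opposite regiochemistry would require a four-membered chelate and a syn addition would leave magnesium out of reach of the oxygen. The isolated chain-end alkene is inert to carbomagnesiation, and excess 10 ends as acrylic acid, which is removed in the aqueous wash.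

Step 5
Reactants: 14 (5R)-4-ethenyl-5-(hexadec-15-en-1-yl)-3-methylfuran-2(5H)-one
Product: 15 (2R)-4-methyl-5-oxo-2-(15-oxopentadecyl)-2,5-dihydrofuran-3-carbaldehyde
Conditions: O3, CH2Cl2, Sudan Red 7B (indicator), −78 °C; then PPh3, −78 °C → rt; crude product used directly
Reagents that add atoms: ozone, [O-][O+]=O
Why: Ozonolysis with reductive work-up: electrophilic ozone should cleave the two monosubstituted C=C bonds far faster than the tetrasubstituted ring C3=C4 bond, which is deactivated by the lactone carbonyl and, after the first cleavage, by the formyl group; the dye shows the end point and the neutral phosphine work-up spares the base-sensitive C5–H.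

Step 6
Reactants: 15 (2R)-4-methyl-5-oxo-2-(15-oxopentadecyl)-2,5-dihydrofuran-3-carbaldehyde
Product: 16 (2R)-2-(14-carboxytetradecyl)-4-methyl-5-oxo-2,5-dihydrofuran-3-carboxylic acid
Conditions: NaClO2, NaH2PO4, 2-methylbut-2-ene, t-BuOH/H2O, 0 °C → rt
Reagents that add atoms: sodium chlorite, [Na+].[O-]Cl=O
Why: Pinnick (Lindgren) oxidation: chlorous acid at pH 3–4 converts both aldehydes into carboxylic acids without touching the ring alkene or epimerising C5, and 2-methylbut-2-ene consumes the hypochlorous acid formed.

Compound list
1 | 11-bromoundec-1-ene | C=CCCCCCCCCCBr | starting material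
2 | ethyl 6-bromohexanoate | CCOC(=O)CCCCCBr | starting material
3 | undec-10-en-1-ylmagnesium bromide | C=CCCCCCCCCC[Mg]Br | intermediate
4 | ethyl heptadec-16-enoate | CCOC(=O)CCCCCCCCCCCCCCC=C | intermediate
5 | N,O-dimethylhydroxylamine hydrochloride | CNOC.Cl | starting material
6 | prop-1-yn-1-ylmagnesium bromide | CC#C[Mg]Br | starting material
7 | N-methoxy-N-methylheptadec-16-enamide (Weinreb amide) | CON(C)C(=O)CCCCCCCCCCCCCCC=C | intermediate
8 | icos-19-en-2-yn-4-one | CC#CC(=O)CCCCCCCCCCCCCCC=C | intermediate
9 | (4R)-icos-19-en-2-yn-4-ol | CC#C[C@@H](CCCCCCCCCCCCCCC=C)O | intermediate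
10 | vinylmagnesium chloride | C=C[Mg]Cl | starting material
11 | carbon dioxide | O=C=O | starting material
12 | (5R)-4-ethenyl-5-(hexadec-15-en-1-yl)-3-methyl-2,5-dihydro-1,2-oxamagnesole (oxamagnesole chelate) | CC1=C(C=C)[C@@H](CCCCCCCCCCCCCCC=C)O[Mg]1 | intermediate
13 | (2Z,4R)-3-ethenyl-4-hydroxy-2-methylicosa-2,19-dienoic acid (hydroxy dienoic acid) | C/C(C(=O)O)=C(C=C)/[C@@H](CCCCCCCCCCCCCCC=C)O | intermediate
14 | (5R)-4-ethenyl-5-(hexadec-15-en-1-yl)-3-methylfuran-2(5H)-one | CC1=C(C=C)[C@@H](CCCCCCCCCCCCCCC=C)OC1=O | intermediate
15 | (2R)-4-methyl-5-oxo-2-(15-oxopentadecyl)-2,5-dihydrofuran-3-carbaldehyde | CC1=C(C=O)[C@@H](CCCCCCCCCCCCCCC=O)OC1=O | intermediate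
16 | (2R)-2-(14-carboxytetradecyl)-4-methyl-5-oxo-2,5-dihydrofuran-3-carboxylic acid | CC1=C(C(=O)O)[C@@H](CCCCCCCCCCCCCCC(=O)O)OC1=O | target

Total step count: 6. Longest linear sequence: 6 steps (1 → 16).

Steps most likely to fail

Step 4. The carbomagnesiation of the secondary alkoxide may stall, or the hindered chelated alkenylmagnesium may take up carbon dioxide poorly and be protonated on work-up, so that the diene alcohol is obtained in place of the lactone. The fallback sets out from 9: the chelate is generated in the same way but quenched with iodine to give (2Z,4R)-3-ethenyl-2-iodoicosa-2,19-dien-4-ol F1. Palladium-catalysed carbonylative lactonisation of this Z-iodo allylic alcohol (CO 1 atm, PdCl2(PPh3)2, Et3N, THF, 50 °C) then brings in C2 and closes O1–C2, returning to the route at 14.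

Step 5. Ozone may attack the ring C3=C4 bond as well, or cleave the conjugated ring vinyl group incompletely, so that the end point is hard to hit. The fallback sets out from 14: Upjohn dihydroxylation (OsO4 cat., NMO, acetone/H2O) should touch only the two monosubstituted alkenes and give (5R)-4-(1,2-dihydroxyethyl)-5-(15,16-dihydroxyhexadecyl)-3-methylfuran-2(5H)-one F2, a mixture at the two new carbinol carbons that is of no consequence. Periodate cleavage (NaIO4, THF/H2O) of both diols returns to the route at 15.

Step 2. Amide formation in the one-flask protocol may be incomplete, or the released amine may add to the ynone during the quench. The fallback sets out from 4: DIBAL-H reduction (CH2Cl2, −78 °C) gives heptadec-16-enal F3, addition of 6 (THF, 0 °C) gives racemic icos-19-en-2-yn-4-ol F4, and Dess–Martin oxidation returns to the route at 8.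

Further compounds
F1 | step 4 | (2Z,4R)-3-ethenyl-2-iodoicosa-2,19-dien-4-ol | C/C(I)=C(C=C)/[C@@H](CCCCCCCCCCCCCCC=C)O
F2 | step 5 | (5R)-4-(1,2-dihydroxyethyl)-5-(15,16-dihydroxyhexadecyl)-3-methylfuran-2(5H)-one (mixture at the two new carbinol carbons) | CC1=C(C(O)CO)[C@@H](CCCCCCCCCCCCCCC(O)CO)OC1=O
F3 | step 2 | heptadec-16-enal | C=CCCCCCCCCCCCCCCC=O
F4 | step 2 | icos-19-en-2-yn-4-ol (racemic) | CC#CC(O)CCCCCCCCCCCCCCC=C
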